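**Plan**

- Locants: ring O1–O2–C3–C4–C5; side chain C1′–C12′ counted from C5 (methyl-bearing C2′ and C4′, phenyl on C12′).
- Retrosynthesis: cut C3–CH2CO2H (peroxycarbenium ion + ketene acetal), open O2–C3 to a β-hydroperoxy ketone, trace C5–O1 to H2O2 opening of an oxetane (C5/C4/C3), the oxetane to the C5 methyl ketone and that to an isopropenyl end. Then cut the chain at C4′–C5′, C3′–C4′, C2′–C3′ and C1′–C2′ as boronic ester homologations.
- Forward: the hydrocarbon chain is assembled first from 2-methylallyl-Bpin by four carbenoid insertions (C2′, C3′, C4′, then the C5′–C12′/phenyl fragment); boron is removed and the 1,2-dioxolane is built last on the terminal alkene.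
- Enabling feature: C4′ is a heteroatom-free methine next to the plain methylene C5′. C4′ can therefore arrive as a configurationally stable secondary boronic ester and C5′ as an α-lithiated benzoate (two donor carbons); the boron left on C5′ is a traceless helper, replaced by H.
- Stereochemistry: C2′ and C4′ by sparteine-controlled lithiation of ethyl TIB ester (reagent control; all 1,2-shifts retentive at the migrating carbon). C5 by catalytic asymmetric Corey–Chaykovsky epoxidation, inverted once in the oxetane perhydrolysis. C3 by addition to the dioxolanyl peroxycarbenium ion anti to the C5 chain (substrate control; epimer separated).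

Key step: step 5

Assumption: 1, 3, 4 and both sparteine enantiomers are taken as purchasable; the (R)-binaphthoxide catalyst of step 8 is assumed to deliver CH2 to the Si face of ketone 18 (if a model methyl ketone shows the opposite sense, the (S)-catalyst is used).

Abbreviations: TIB = 2,4,6-triisopropylbenzoyl; pin = pinacolato.

**Route**

Step 1
Reactants: 1 8-phenyloctan-1-ol
Product: 2 8-phenyloctyl 2,4,6-tri(propan-2-yl)benzoate
Conditions: TIBCl, Et3N, DMAP (cat.), CH2Cl2, 0 °C → reflux
Reagents that add atoms: 2,4,6-triisopropylbenzoyl chloride, CC(C)c1cc(C(C)C)c(C(Cl)=O)c(C(C)C)c1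
Why: DMAP-catalysed esterification of the primary alcohol installs the hindered aroyl group that directs α-lithiation and later acts as the leaving group of the 1,2-metallate shift.

Step 2
Reactants: 3 4,4,5,5-tetramethyl-2-(2-methylprop-2-en-1-yl)-1,3,2-dioxaborolane, 4 ethyl 2,4,6-tri(propan-2-yl)benzoate
Product: 7 4,4,5,5-tetramethyl-2-[(2R)-4-methylpent-4-en-2-yl]-1,3,2-dioxaborolane, via lithiated benzoate 5 (not isolated), via boronate complex 6 (not isolated)
Conditions: 4, s-BuLi, (−)-sparteine, Et2O, −78 °C, 5 h; then 3, −78 °C, 1 h; then 35 °C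
Reagents that add atoms: none
Why: Lithiation–borylation: sparteine-mediated removal of the pro-S hydrogen gives the (S)-carbenoid, borylation is retentive and the 2-methylallyl group migrates with inversion at carbon (1,2-metallate rearrangement), so C2′ is set by reagent control as the (R)-boronic ester.

Step 3
Reactants: 7 4,4,5,5-tetramethyl-2-[(2R)-4-methylpent-4-en-2-yl]-1,3,2-dioxaborolane
Product: 9 2-[(2S)-2,4-dimethylpent-4-en-1-yl]-4,4,5,5-tetramethyl-1,3,2-dioxaborolane, via chloromethyl boronate 8 (not isolated)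
Conditions: BrCH2Cl, n-BuLi, Et2O, −78 °C → rt
Reagents that add atoms: bromochloromethane (as LiCH2Cl), ClCBr
Why: Matteson homologation inserts C3′ by a 1,2-metallate shift that is retentive at the migrating C2′ (the descriptor changes to S only through the CIP priorities).

Step 4
Reactants: 9 2-[(2S)-2,4-dimethylpent-4-en-1-yl]-4,4,5,5-tetramethyl-1,3,2-dioxaborolane, 4 ethyl 2,4,6-tri(propan-2-yl)benzoate
Product: 12 2-[(2S,4S)-4,6-dimethylhept-6-en-2-yl]-4,4,5,5-tetramethyl-1,3,2-dioxaborolane, via lithiated benzoate 10 (not isolated), via boronate complex 11 (not isolated)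
Conditions: 4, s-BuLi, (+)-sparteine, Et2O, −78 °C, 5 h; then 9, −78 °C, 1 h; then 35 °C
Reagents that add atoms: none
Why: A second lithiation–borylation with the (R)-carbenoid from (+)-sparteine sets C4′ as the (S)-boronic ester by reagent control, independent of C2′, which gives the anti-1,3-dimethyl array.

Step 5
Reactants: 12 2-[(2S,4S)-4,6-dimethylhept-6-en-2-yl]-4,4,5,5-tetramethyl-1,3,2-dioxaborolane, 2 8-phenyloctyl 2,4,6-tri(propan-2-yl)benzoate
Product: 15 4,4,5,5-tetramethyl-2-[(9S,11S)-9,11,13-trimethyl-1-phenyltetradec-13-en-8-yl]-1,3,2-dioxaborolane (both epimers at the boron-bearing C8), via lithiated benzoate 13 (not isolated), via boronate complex 14 (not isolated)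
Conditions: 2, s-BuLi, TMEDA, Et2O, −78 °C, 5 h; then 12, −78 °C, 1 h; then 35 °C, 16 h
Reagents that add atoms: none
Why: α-Lithiation of benzoate 2 gives a primary α-oxyalkyllithium that adds to the boron of 12, and the tetracoordinate boronate 14 then undergoes a 1,2-metallate rearrangement in which the C4′ group migrates from boron to the lithiated carbon with loss of triisopropylbenzoate, forming the C4′–C5′ bond. The closest known reaction type is the lithiation–borylation homologation of secondary pinacol boronic esters with lithiated primary benzoates, as used in iterative assembly-line synthesis and in traceless lithiation–borylation–protodeboronation fragment unions. No ring is closed. C4′ migrates with retention, so its configuration is the one installed in step 4 (the S descriptor in 15 is only a CIP change caused by boron on the neighbouring carbon), while the new boron-bearing carbon is a temporary, deliberately uncontrolled stereocentre that is erased in step 6. The step needs selectivity for boron over the 1,1-disubstituted alkene and complete migration of the hindered secondary alkyl group instead of pinacol-oxygen migration or reversal, which the unfunctionalised hydrocarbon skeleton, the good benzoate leaving group and warming to 35 °C should secure. It is a union of two formally nucleophilic carbons, possible because the carbenoid carbon turns electrophilic once the boronate has formed.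

Step 6
Reactants: 15 4,4,5,5-tetramethyl-2-[(9S,11S)-9,11,13-trimethyl-1-phenyltetradec-13-en-8-yl]-1,3,2-dioxaborolane
Product: 17 (4S,6R)-2,4,6-trimethyl-14-phenyltetradec-1-ene, via arylboronate complex 16 (not isolated)
Conditions: 3,5-(CF3)2C6H3Br, n-BuLi, THF, −78 °C; then 15, −78 °C → rt; then Mn(OAc)3·2H2O, 4-tert-butylcatechol, rt → 50 °C
Reagents that add atoms: none
Why: Radical protodeboronation: one-electron oxidation of the aryl boronate complex by Mn(OAc)3 releases the secondary alkyl radical at C5′, which abstracts hydrogen from the catechol; C2′ and C4′ are not involved.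

Step 7
Reactants: 17 (4S,6R)-2,4,6-trimethyl-14-phenyltetradec-1-ene
Product: 18 (4S,6R)-4,6-dimethyl-14-phenyltetradecan-2-one
Conditions: O3, CH2Cl2/MeOH, −78 °C; then Me2S, −78 °C → rt
Reagents that add atoms: ozone, [O-][O+]=O
Why: Ozonolysis with reductive work-up cleaves the electron-rich 1,1-disubstituted alkene to the methyl ketone far faster than ozone attacks the monoalkylbenzene ring at −78 °C.

Step 8
Reactants: 18 (4S,6R)-4,6-dimethyl-14-phenyltetradecan-2-one
Product: 19 (2R)-2-[(2S,4R)-2,4-dimethyl-12-phenyldodecyl]-2-methyloxirane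
Conditions: Me3S(O)I, NaH, THF; then 18, LaLi3[(R)-binaphthoxide]3 (5 mol %), (2,4,6-(MeO)3C6H2)3P=O (5 mol %), 5 Å MS, THF, rt
Reagents that add atoms: trimethylsulfoxonium iodide (CH2 source via dimethylsulfoxonium methylide), C[S+](C)(C)=O.[I-]
Why: Catalytic asymmetric Corey–Chaykovsky epoxidation of a methyl ketone sets C5 by catalyst control as the (R)-epoxide, the opposite spatial sense to the target because this centre is inverted in step 12.

Step 9
Reactants: 19 (2R)-2-[(2S,4R)-2,4-dimethyl-12-phenyldodecyl]-2-methyloxirane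
Product: 20 (4S,6S,8R)-4,6,8-trimethyl-16-phenylhexadec-1-en-4-ol
Conditions: CH2=CHMgBr, CuI (10 mol %), THF, −40 → 0 °C
Reagents that add atoms: vinylmagnesium bromide, C=C[Mg]Br
Why: Copper-catalysed Grignard opening of the 2,2-disubstituted epoxide at its CH2 terminus (SN2) adds the C3 unit and leaves the quaternary carbinol centre untouched (S by CIP change only).

Step 10
Reactants: 20 (4S,6S,8R)-4,6,8-trimethyl-16-phenylhexadec-1-en-4-ol
Product: 21 (4R,6S,8R)-4,6,8-trimethyl-16-phenylhexadecane-2,4-diol (both epimers at C2)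
Conditions: Co(acac)2 (20 mol %), PhSiH3, O2 (1 atm), THF, rt
Reagents that add atoms: dioxygen, O=O
Why: Mukaiyama hydration (hydrogen-atom transfer to the vinyl group, O2 capture, reduction) gives the Markovnikov secondary alcohol; the new carbinol centre is uncontrolled and is oxidised away in step 13.

Step 11
Reactants: 21 (4R,6S,8R)-4,6,8-trimethyl-16-phenylhexadecane-2,4-diol
Product: 23 (2R)-2-[(2S,4R)-2,4-dimethyl-12-phenyldodecyl]-2,4-dimethyloxetane (both epimers at C4), via mesylate 22 (not isolated)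
Conditions: MsCl, Et3N, CH2Cl2, −20 °C; then KOtBu, THF, 0 °C → rt
Reagents that add atoms: none
Why: Selective mesylation of the secondary hydroxyl followed by intramolecular Williamson etherification (4-exo-tet) by the tertiary alkoxide closes the oxetane with retention at the quaternary carbon, whose C–O bond is not broken.

Step 12
Reactants: 23 (2R)-2-[(2S,4R)-2,4-dimethyl-12-phenyldodecyl]-2,4-dimethyloxetane
Product: 24 (4S,6S,8R)-4-hydroperoxy-4,6,8-trimethyl-16-phenylhexadecan-2-ol (both epimers at C2)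
Conditions: anhydrous H2O2 in Et2O, TMSOTf (0.3 equiv), Et2O, −78 → 0 °C
Reagents that add atoms: hydrogen peroxide, OO
Why: Lewis-acid-promoted perhydrolysis of the oxetane: H2O2 attacks the activated ring at the more substituted carbon in a loose SN2 process with inversion, which sets the (S)-tertiary hydroperoxide at C5.

Step 13
Reactants: 24 (4S,6S,8R)-4-hydroperoxy-4,6,8-trimethyl-16-phenylhexadecan-2-ol
Product: 27 (5S)-5-[(2S,4R)-2,4-dimethyl-12-phenyldodecyl]-3-methoxy-3,5-dimethyl-1,2-dioxolane (both epimers at C3), via hydroperoxy ketone 25 (not isolated), via dioxolanol 26 (not isolated)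
Conditions: Dess–Martin periodinane, NaHCO3, CH2Cl2, 0 °C; then MeOH, TsOH·H2O (cat.), 3 Å MS, rt
Reagents that add atoms: methanol, CO
Why: Dess–Martin oxidation of the secondary alcohol (the tertiary hydroperoxide has no α-hydrogen) gives the β-hydroperoxy ketone, which closes to the five-membered peroxyhemiketal (5-exo-trig) and is ketalised by acidic methanol; C5 is unaffected.

Step 14
Reactants: 27 (5S)-5-[(2S,4R)-2,4-dimethyl-12-phenyldodecyl]-3-methoxy-3,5-dimethyl-1,2-dioxolane
Product: 29 methyl 2-[(3R,5S)-5-[(2S,4R)-2,4-dimethyl-12-phenyldodecyl]-3,5-dimethyl-1,2-dioxolan-3-yl]acetate, via peroxycarbenium ion 28 (not isolated)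
Conditions: CH2=C(OMe)OTBS, TiCl4, CH2Cl2, −78 °C
Reagents that add atoms: tert-butyl[(1-methoxyethenyl)oxy]dimethylsilane, C=C(OC)O[Si](C)(C)C(C)(C)C
Why: TiCl4 ionises the peroxyketal to the cyclic peroxycarbenium ion, which is trapped by the silyl ketene acetal (Mukaiyama-type addition); the nucleophile should approach anti to the larger, β-branched C5 substituent, placing CH2CO2Me trans to the chain (3R), and the 3S epimer is removed by chromatography.

Step 15
Reactants: 29 methyl 2-[(3R,5S)-5-[(2S,4R)-2,4-dimethyl-12-phenyldodecyl]-3,5-dimethyl-1,2-dioxolan-3-yl]acetate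
Product: 30 2-[(3R,5S)-5-[(2S,4R)-2,4-dimethyl-12-phenyldodecyl]-3,5-dimethyl-1,2-dioxolan-3-yl]acetic acid
Conditions: LiOH·H2O, THF/MeOH/H2O, 0 °C → rt; then 1 M HCl to pH 3
Reagents that add atoms: water (as LiOH/H2O), O
Why: Saponification; the fully substituted dioxolane has no ring C–H for base-induced Kornblum–DeLaMare cleavage, and the carboxylate formed resists retro-oxa-Michael opening.

**Compound list**

1 | 8-phenyloctan-1-ol | OCCCCCCCCc1ccccc1 | starting material
2 | 8-phenyloctyl 2,4,6-tri(propan-2-yl)benzoate | CC(C)c1cc(C(C)C)c(C(=O)OCCCCCCCCc2ccccc2)c(C(C)C)c1 | intermediate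
3 | 4,4,5,5-tetramethyl-2-(2-methylprop-2-en-1-yl)-1,3,2-dioxaborolane | CC(=C)CB1OC(C)(C)C(C)(C)O1 | starting material
4 | ethyl 2,4,6-tri(propan-2-yl)benzoate | CCOC(=O)c1c(C(C)C)cc(C(C)C)cc1C(C)C | starting material
5 | (1S)-1-lithioethyl 2,4,6-tri(propan-2-yl)benzoate ((−)-sparteine complex) | C[C@H]([Li])OC(=O)c1c(C(C)C)cc(C(C)C)cc1C(C)C | intermediate
6 | lithium [(1S)-1-(TIB-oxy)ethyl](2-methylprop-2-en-1-yl)(pinacolato)borate | C[C@H]([B-]1(CC(C)=C)OC(C)(C)C(C)(C)O1)OC(=O)c1c(C(C)C)cc(C(C)C)cc1C(C)C.[Li+] | intermediate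
7 | 4,4,5,5-tetramethyl-2-[(2R)-4-methylpent-4-en-2-yl]-1,3,2-dioxaborolane | C[C@H](CC(C)=C)B1OC(C)(C)C(C)(C)O1 | intermediate
8 | lithium (chloromethyl)[(2R)-4-methylpent-4-en-2-yl](pinacolato)borate | [Li+].ClC[B-]1([C@H](C)CC(C)=C)OC(C)(C)C(C)(C)O1 | intermediate
9 | 2-[(2S)-2,4-dimethylpent-4-en-1-yl]-4,4,5,5-tetramethyl-1,3,2-dioxaborolane | CC1(C)OB(C[C@H](C)CC(C)=C)OC1(C)C | intermediate
10 | (1R)-1-lithioethyl 2,4,6-tri(propan-2-yl)benzoate ((+)-sparteine complex) | C[C@@H]([Li])OC(=O)c1c(C(C)C)cc(C(C)C)cc1C(C)C | intermediate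
11 | lithium [(1R)-1-(TIB-oxy)ethyl][(2S)-2,4-dimethylpent-4-en-1-yl](pinacolato)borate | C[C@@H]([B-]1(C[C@H](C)CC(C)=C)OC(C)(C)C(C)(C)O1)OC(=O)c1c(C(C)C)cc(C(C)C)cc1C(C)C.[Li+] | intermediate
12 | 2-[(2S,4S)-4,6-dimethylhept-6-en-2-yl]-4,4,5,5-tetramethyl-1,3,2-dioxaborolane | C[C@H](B1OC(C)(C)C(C)(C)O1)C[C@H](C)CC(C)=C | intermediate
13 | 1-lithio-8-phenyloctyl 2,4,6-tri(propan-2-yl)benzoate (TMEDA complex, racemic at the lithiated carbon) | [Li]C(CCCCCCCc1ccccc1)OC(=O)c1c(C(C)C)cc(C(C)C)cc1C(C)C | intermediate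
14 | lithium [(2S,4S)-4,6-dimethylhept-6-en-2-yl][8-phenyl-1-(TIB-oxy)octyl](pinacolato)borate (both configurations at the benzoate-bearing carbon) | C[C@H]([B-]1(C(CCCCCCCc2ccccc2)OC(=O)c2c(C(C)C)cc(C(C)C)cc2C(C)C)OC(C)(C)C(C)(C)O1)C[C@H](C)CC(C)=C.[Li+] | intermediate
15 | 4,4,5,5-tetramethyl-2-[(9S,11S)-9,11,13-trimethyl-1-phenyltetradec-13-en-8-yl]-1,3,2-dioxaborolane (both epimers at C8) | C[C@H](C(CCCCCCCc1ccccc1)B1OC(C)(C)C(C)(C)O1)C[C@H](C)CC(C)=C | intermediate
16 | lithium [3,5-bis(trifluoromethyl)phenyl][(9S,11S)-9,11,13-trimethyl-1-phenyltetradec-13-en-8-yl](pinacolato)borate | C[C@H](C(CCCCCCCc1ccccc1)[B-]1(c2cc(C(F)(F)F)cc(C(F)(F)F)c2)OC(C)(C)C(C)(C)O1)C[C@H](C)CC(C)=C.[Li+] | intermediate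
17 | (4S,6R)-2,4,6-trimethyl-14-phenyltetradec-1-ene | C[C@H](CCCCCCCCc1ccccc1)C[C@H](C)CC(C)=C | intermediate
18 | (4S,6R)-4,6-dimethyl-14-phenyltetradecan-2-one | C[C@H](CCCCCCCCc1ccccc1)C[C@H](C)CC(C)=O | intermediate
19 | (2R)-2-[(2S,4R)-2,4-dimethyl-12-phenyldodecyl]-2-methyloxirane | C[C@H](CCCCCCCCc1ccccc1)C[C@H](C)C[C@]1(C)CO1 | intermediate
20 | (4S,6S,8R)-4,6,8-trimethyl-16-phenylhexadec-1-en-4-ol | C[C@H](CCCCCCCCc1ccccc1)C[C@H](C)C[C@](O)(C)CC=C | intermediate
21 | (4R,6S,8R)-4,6,8-trimethyl-16-phenylhexadecane-2,4-diol (both epimers at C2) | C[C@H](CCCCCCCCc1ccccc1)C[C@H](C)C[C@](O)(C)CC(C)O | intermediate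
22 | (4R,6S,8R)-4-hydroxy-4,6,8-trimethyl-16-phenylhexadecan-2-yl methanesulfonate (both epimers at C2) | C[C@H](CCCCCCCCc1ccccc1)C[C@H](C)C[C@](O)(C)CC(C)OS(C)(=O)=O | intermediate
23 | (2R)-2-[(2S,4R)-2,4-dimethyl-12-phenyldodecyl]-2,4-dimethyloxetane (both epimers at C4) | C[C@H](CCCCCCCCc1ccccc1)C[C@H](C)C[C@]1(C)CC(C)O1 | intermediate
24 | (4S,6S,8R)-4-hydroperoxy-4,6,8-trimethyl-16-phenylhexadecan-2-ol (both epimers at C2) | C[C@H](CCCCCCCCc1ccccc1)C[C@H](C)C[C@@](OO)(C)CC(C)O | intermediate
25 | (4S,6S,8R)-4-hydroperoxy-4,6,8-trimethyl-16-phenylhexadecan-2-one | C[C@H](CCCCCCCCc1ccccc1)C[C@H](C)C[C@@](OO)(C)CC(C)=O | intermediate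
26 | (5S)-5-[(2S,4R)-2,4-dimethyl-12-phenyldodecyl]-3,5-dimethyl-1,2-dioxolan-3-ol (both epimers at C3) | C[C@H](CCCCCCCCc1ccccc1)C[C@H](C)C[C@@]1(C)CC(C)(O)OO1 | intermediate
27 | (5S)-5-[(2S,4R)-2,4-dimethyl-12-phenyldodecyl]-3-methoxy-3,5-dimethyl-1,2-dioxolane (both epimers at C3) | C[C@H](CCCCCCCCc1ccccc1)C[C@H](C)C[C@@]1(C)CC(C)(OC)OO1 | intermediate
28 | (5S)-5-[(2S,4R)-2,4-dimethyl-12-phenyldodecyl]-3,5-dimethyl-4,5-dihydro-1,2-dioxol-2-ium methoxytetrachlorotitanate (peroxycarbenium ion) | C[C@H](CCCCCCCCc1ccccc1)C[C@H](C)C[C@@]1(C)CC(C)=[O+]O1.CO[Ti-](Cl)(Cl)(Cl)Cl | intermediate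
29 | methyl 2-[(3R,5S)-5-[(2S,4R)-2,4-dimethyl-12-phenyldodecyl]-3,5-dimethyl-1,2-dioxolan-3-yl]acetate | C[C@H](CCCCCCCCc1ccccc1)C[C@H](C)C[C@@]1(C)C[C@](C)(CC(=O)OC)OO1 | intermediate
30 | 2-[(3R,5S)-5-[(2S,4R)-2,4-dimethyl-12-phenyldodecyl]-3,5-dimethyl-1,2-dioxolan-3-yl]acetic acid | C[C@H](CCCCCCCCc1ccccc1)C[C@H](C)C[C@@]1(C)C[C@](C)(CC(=O)O)OO1 | target

**Step count and risks**

Total steps: 15. Longest linear sequence: 14 (steps 2–15, from 3 and 4); step 1 is a one-step branch.

Most likely to fail, first: step 14. The planar peroxycarbenium carbon may be attacked with poor facial discrimination, because C5 carries a methyl group and a CH2-linked chain of similar effective size, so the two C3 epimers could form in near-equal amounts. The fallback sets out from 27 and introduces the C3 substituent as an allyl group instead. Hosomi–Sakurai-type allylation of the same peroxyketal (allyltrimethylsilane, SnCl4, CH2Cl2, −78 °C) has a later, more sterically demanding transition state, and its epimers should be easier to separate; it would give (3S,5S)-5-[(2S,4R)-2,4-dimethyl-12-phenyldodecyl]-3,5-dimethyl-3-(prop-2-en-1-yl)-1,2-dioxolane F1. Ozonolysis with Me2S work-up would give 2-[(3R,5S)-5-[(2S,4R)-2,4-dimethyl-12-phenyldodecyl]-3,5-dimethyl-1,2-dioxolan-3-yl]acetaldehyde F2. Pinnick oxidation (NaClO2, NaH2PO4, 2-methylbut-2-ene) then returns to the route at 30, bypassing 29.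

Second: step 13. The free tertiary hydroperoxide may be lost during the alcohol oxidation, through ligand exchange at iodine followed by O–O homolysis or fragmentation. The fallback sets out from 24 and masks the hydroperoxide first. Silylation of the more acidic OOH (Et3SiCl, imidazole, DMF, −20 °C) would give (4S,6S,8R)-4,6,8-trimethyl-16-phenyl-4-[(triethylsilyl)peroxy]hexadecan-2-ol F3. Dess–Martin oxidation would give (4S,6S,8R)-4,6,8-trimethyl-16-phenyl-4-[(triethylsilyl)peroxy]hexadecan-2-one F4. TsOH in MeOH should then cleave the silyl peroxide, close the peroxyhemiketal and ketalise it, returning to the route at 27.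

Third: step 11. The γ-oxido mesylate may undergo Grob-type fragmentation (back to ketone 18 and propene) or E2 elimination instead of 4-exo-tet closure. The fallback sets out from 20 and skips 21 and 22: a cobalt-hydride cycloisomerisation of the homoallylic alcohol (Co(salen) catalyst, C16H14CoN2O2, with N-fluoro-2,4,6-trimethylpyridinium triflate and (Me2SiH)2O). Markovnikov hydrogen-atom transfer to the vinyl group and radical–polar crossover give a secondary alkylcobalt electrophile that the tertiary hydroxyl captures, forming 23 directly. This fallback makes no new compound (none F0).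

Further compounds
F1 | step 14 | (3S,5S)-5-[(2S,4R)-2,4-dimethyl-12-phenyldodecyl]-3,5-dimethyl-3-(prop-2-en-1-yl)-1,2-dioxolane | C[C@H](CCCCCCCCc1ccccc1)C[C@H](C)C[C@@]1(C)C[C@](C)(CC=C)OO1
F2 | step 14 | 2-[(3R,5S)-5-[(2S,4R)-2,4-dimethyl-12-phenyldodecyl]-3,5-dimethyl-1,2-dioxolan-3-yl]acetaldehyde | C[C@H](CCCCCCCCc1ccccc1)C[C@H](C)C[C@@]1(C)C[C@](C)(CC=O)OO1
F3 | step 13 | (4S,6S,8R)-4,6,8-trimethyl-16-phenyl-4-[(triethylsilyl)peroxy]hexadecan-2-ol | C[C@H](CCCCCCCCc1ccccc1)C[C@H](C)C[C@@](OO[Si](CC)(CC)CC)(C)CC(C)O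
F4 | step 13 | (4S,6S,8R)-4,6,8-trimethyl-16-phenyl-4-[(triethylsilyl)peroxy]hexadecan-2-one | C[C@H](CCCCCCCCc1ccccc1)C[C@H](C)C[C@@](OO[Si](CC)(CC)CC)(C)CC(C)=O
F0 | step 11 | none | none
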